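**Count first.** Count the reagent before anything else: the green, teal and violet runs held it at 1.2 equiv, so none of them varied it independently.

| flask | left-handed substrate | right-handed substrate | reagent | free catalyst | remark |
|---|---|---|---|---|---|
| green | 0.67 M | 0.67 M | 1.2 equiv | 0.37 mol% | run made earlier |
| teal | 1.5 M | 1.5 M | 1.2 equiv | 0.37 mol% | run made earlier |
| violet | 1 M | 1 M | 1.2 equiv | 0.74 mol% | run made earlier |
| flask | 1.0 M | 1.0 M | 1.20 equiv | 0.37 mol% |  |

| run | time / min | left-handed product / % | left-handed substrate / % |
|---|---|---|---|
| green | 10.0 | 10.2 | 40.0 |
| green | 20.0 | 16.8 | 32.8 |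
| green | 25.0 | 18.8 | 30.9 |
| green | 40.0 | 27.3 | 24.4 |
| teal | 10.0 | 21.3 | 28.3 |
| teal | 20.0 | 29.0 | 18.7 |
| teal | 25.0 | 33.3 | 16.9 |
| teal | 40.0 | 39.1 | 11.0 |
| violet | 10.0 | 24.6 | 24.9 |
| violet | 20.0 | 33.9 | 16.0 |
| violet | 25.0 | 35.3 | 11.6 |
| violet | 40.0 | 43.2 | 8.0 |

(each reading ± 1 percentage point)

* apparent order in reagent when 10% of the left-handed substrate and right-handed substrate together are converted (percent change of the rate of making left-handed product for one percent more reagent charged)

- free catalyst is single-handed; left-handed substrate and right-handed substrate are mirror images of each other, charged as a racemate, each of them at the stated concentration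

**One number.** Assume each product formed spends one reagent. At 10% conversion of both substrates together, 16.7% of the reagent charge is spent. Add a little more reagent and, at the same conversion, the same amount is spent, so the remainder grows by a larger percentage. The reagent multiplier, charge divided by charge minus spent amount, is 1.20.

**Both ends.** If the step using reagent is rate-limiting and first order in reagent, the rate follows the remaining reagent and the apparent order equals the multiplier. If reagent has no effect on the rate, the order is zero.

**The test.** The teal run gained 21 percentage points of left-handed product by 10.0 min, but only 7.7 points more by 20.0 min. Following left-handed substrate alone, at a steady fraction per ten minutes, the second gain comes to 12 points; the reading is less, and I read that shortfall, with its scatter, as a hint that reagent in the teal run may disappear faster than product shows. My estimate for the flask is therefore the multiplier or slightly above.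

**The flask.** The forecast gives 0.5, allowing a higher value if “the substrate partly saturates the catalyst”. The flask gives 1.3, more than the multiplier.

    free catalyst + left-handed substrate ⇌ catalyst intermediate A (K = 3.20 M⁻¹, k = 127 M⁻¹ min⁻¹)
    free catalyst + right-handed substrate ⇌ catalyst intermediate B (K = 1.15 M⁻¹, k = 96.6 M⁻¹ min⁻¹)
    reagent + catalyst intermediate A → free catalyst + left-handed product (k = 28.0 M⁻¹ min⁻¹)
    reagent + catalyst intermediate B → free catalyst + right-handed product (k = 1.26 M⁻¹ min⁻¹)
    reagent ⇌ dormant form (K = 1.00, k = 0.201 min⁻¹)

At 0.100 h, products of both hands have spent 18.1% of the reagent, making the multiplier 1.22. Reagent, however, stands at 42.5% of its charge, and the dormant form, at 0.473 M, holds 39.4%.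

(The readings stem from a simulated flask on assumed constants; noise was put on by code.)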